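The plan reads the ring alkene C2=C3, flanked by the carbonyl C1 and the carbinol C4, as the mark of a cyclohexa-1,3-diene that has taken up O2 across its ends. That diene is made in one operation: an inverse-electron-demand Diels–Alder reaction of 2-pyrone with the silyl enol ether of the methyl ketone from oleic acid, then loss of CO2 from the bridged lactone, forms the ring bonds C1–C6 and C4–C5. The precursor is thus a pyrone and an open-chain enol ether. Singlet oxygen and a Kornblum–DeLaMare rearrangement set the trans diol and the enone; a lipase resolution gives the (4S,5S) enantiomer.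

Key step: step 3

Remark: ring positions are numbered as in the target (C1 carbonyl, C2=C3, C4 secondary carbinol, C5 tertiary carbinol, C6 CH2). Compounds 5 to 8 are racemic; 7, 8 and F2 are written as the enantiomer of the target series to show the relative configuration.

Step 1
Reactants: 1 oleic acid, (9Z)-octadec-9-enoic acid
Product: 2 (10Z)-nonadec-10-en-2-one
Conditions: MeLi (2.2 equiv), Et2O, 0 °C to rt; then H2O
Reagents that add atoms: methyllithium ([Li]C)
Why: The first equivalent forms the lithium carboxylate and the second adds to give a dilithium gem-diolate that collapses to the methyl ketone only on hydrolysis (organolithium addition to a carboxylate), so over-addition should be small and the isolated Z-alkene is untouched.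

Step 2
Reactants: 2 (10Z)-nonadec-10-en-2-one
Product: 3 triethyl{[(10Z)-nonadeca-1,10-dien-2-yl]oxy}silane
Conditions: LiN(i-Pr)2 (1.1 equiv), THF, −78 °C; Et3SiCl (1.2 equiv), −78 °C to 0 °C
Reagents that add atoms: chlorotriethylsilane (CC[Si](CC)(CC)Cl)
Why: Kinetic deprotonation by the hindered amide at low temperature should take a proton of the methyl group and not of the chain methylene, and O-silylation of that terminal enolate gives the 1,1-disubstituted silyl enol ether (kinetic silyl enol ether formation).

Step 3
Reactants: 3 triethyl{[(10Z)-nonadeca-1,10-dien-2-yl]oxy}silane; 4 2H-pyran-2-one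
Product: 6 triethyl({1-[(8Z)-heptadec-8-en-1-yl]cyclohexa-2,4-dien-1-yl}oxy)silane (racemic), via bridged lactone 5 (not isolated)
Conditions: 4 (2 equiv), CH2Cl2, 12 kbar, 40 °C; excess 4 removed under vacuum; then toluene, Et3N (5 mol%), 110 °C
Reagents that add atoms: none
Why: The electron-poor 2-pyrone acts as the 4π partner (its C3 to C6) and the electron-rich enol ether as the 2π partner in an inverse-electron-demand Diels–Alder reaction, the closest known type being the cycloaddition of 2-pyrones with enol ethers followed by thermal loss of CO2. The carbocycle is closed by a concerted, asynchronous [4+2] cycloaddition that gives the 2-oxabicyclo[2.2.2]octenone 5, and the lactone bridge then leaves as CO2 in a retro-[4+2] step once the pressure is released and the solution is heated. The only stereocentre that survives, the quaternary carbinol carbon, is formed without facial bias and is therefore racemic. The endo, exo and regioisomeric forms of 5 should all converge on the one diene, because their bridgehead centres become sp2 carbons. The step needs chemoselectivity for the enol ether C=C over the isolated Z-alkene, which the oxygen donor secures by raising the HOMO of that alkene alone, and it must not lose silanol to give an arene, which the absence of acid (amine additive) should secure. High pressure is chosen because it speeds up the cycloaddition of the unactivated pyrone and holds back CO2 loss until the adduct has formed.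

Step 4
Reactants: 6 triethyl({1-[(8Z)-heptadec-8-en-1-yl]cyclohexa-2,4-dien-1-yl}oxy)silane (racemic)
Product: 8 rac-(4S*,5S*)-5-[(8Z)-heptadec-8-en-1-yl]-4-hydroxy-5-[(triethylsilyl)oxy]cyclohex-2-en-1-one, via bicyclic endoperoxide 7 (not isolated)
Conditions: O2, 5,10,15,20-tetraphenylporphyrin (1 mol%), visible light, CH2Cl2, −78 °C; then Et3N (2 equiv), −78 °C to 0 °C
Reagents that add atoms: dioxygen (O=O)
Why: Singlet oxygen should add to the s-cis diene in a [4+2] cycloaddition on the face anti to the pseudo-axial silyloxy group, which sets the C4–O bond trans to the C5–O bond, and the amine should then remove the less hindered bridgehead hydrogen next to CH2 so that O–O cleavage (Kornblum–DeLaMare rearrangement) gives the C1 carbonyl and the C4 hydroxyl, while the isolated Z-alkene can react only by the much slower ene pathway.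

Step 5
Reactants: 8 rac-(4S*,5S*)-5-[(8Z)-heptadec-8-en-1-yl]-4-hydroxy-5-[(triethylsilyl)oxy]cyclohex-2-en-1-one
Product: 9 (4S,5S)-5-[(8Z)-heptadec-8-en-1-yl]-4-hydroxy-5-[(triethylsilyl)oxy]cyclohex-2-en-1-one
Conditions: lipase from Burkholderia cepacia (immobilised), vinyl acetate (3 equiv), t-BuOMe, 30 °C, run past half conversion; chromatography
Reagents that add atoms: none
Why: Lipase-catalysed acyl transfer (enzymatic kinetic resolution of a secondary alcohol) should acetylate the (4R)-carbinol faster, as the empirical size rule predicts for a carbinol flanked by a small vinylic CH and a bulky fully substituted carbon, so the (4S,5S)-alcohol is recovered with both stereocentres in the required absolute sense.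

Step 6
Reactants: 9 (4S,5S)-5-[(8Z)-heptadec-8-en-1-yl]-4-hydroxy-5-[(triethylsilyl)oxy]cyclohex-2-en-1-one
Product: 10 (4S,5S)-5-[(8Z)-heptadec-8-en-1-yl]-4,5-dihydroxycyclohex-2-en-1-one
Conditions: HF·pyridine, pyridine, THF, 0 °C to rt
Reagents that add atoms: none
Why: Fluoride cleavage of the tertiary silyl ether under buffered, weakly acidic conditions (desilylation) frees the tertiary alcohol without base, so neither retro-aldol opening nor β-elimination of the β-hydroxy ketone is expected and no stereocentre is touched.

Compound list
1 | oleic acid, (9Z)-octadec-9-enoic acid | CCCCCCCC/C=C\CCCCCCCC(=O)O | starting material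
2 | (10Z)-nonadec-10-en-2-one | CCCCCCCC/C=C\CCCCCCCC(C)=O | intermediate
3 | triethyl{[(10Z)-nonadeca-1,10-dien-2-yl]oxy}silane | CCCCCCCC/C=C\CCCCCCCC(=C)O[Si](CC)(CC)CC | intermediate
4 | 2H-pyran-2-one (2-pyrone) | O=C1C=CC=CO1 | starting material
5 | 8-[(8Z)-heptadec-8-en-1-yl]-8-[(triethylsilyl)oxy]-2-oxabicyclo[2.2.2]oct-5-en-3-one, racemic mixture of endo and exo isomers | CCCCCCCC/C=C\CCCCCCCC1(O[Si](CC)(CC)CC)CC2OC(=O)C1C=C2 | intermediate
6 | triethyl({1-[(8Z)-heptadec-8-en-1-yl]cyclohexa-2,4-dien-1-yl}oxy)silane, racemic | CCCCCCCC/C=C\CCCCCCCC1(O[Si](CC)(CC)CC)CC=CC=C1 | intermediate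
7 | 7-[(8Z)-heptadec-8-en-1-yl]-7-[(triethylsilyl)oxy]-2,3-dioxabicyclo[2.2.2]oct-5-ene, racemic, peroxide bridge anti to the silyloxy group | CCCCCCCC/C=C\CCCCCCC[C@]1(O[Si](CC)(CC)CC)C[C@H]2C=C[C@@H]1OO2 | intermediate
8 | rac-(4S*,5S*)-5-[(8Z)-heptadec-8-en-1-yl]-4-hydroxy-5-[(triethylsilyl)oxy]cyclohex-2-en-1-one | CCCCCCCC/C=C\CCCCCCC[C@]1(O[Si](CC)(CC)CC)CC(=O)C=C[C@@H]1O | intermediate
9 | (4S,5S)-5-[(8Z)-heptadec-8-en-1-yl]-4-hydroxy-5-[(triethylsilyl)oxy]cyclohex-2-en-1-one | CCCCCCCC/C=C\CCCCCCC[C@]1(O[Si](CC)(CC)CC)CC(=O)C=C[C@@H]1O | intermediate
10 | (4S,5S)-5-[(8Z)-heptadec-8-en-1-yl]-4,5-dihydroxycyclohex-2-en-1-one | CCCCCCCC/C=C\CCCCCCC[C@]1(O)CC(=O)C=C[C@@H]1O | target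

Total step count: 6
Longest linear sequence: 6 steps (1 → 2 → 3 → 6 → 8 → 9 → 10)

Steps most likely to fail

Step 3. The cycloaddition may be too slow for an unactivated pyrone and a hindered 1,1-disubstituted enol ether, and the diene may lose silanol and aromatise while CO2 is driven off. The fallback sets out from 3, which would be heated with 3-bromo-2H-pyran-2-one (O=C1OC=CC=C1Br, a more reactive, ambiphilic pyrone) in toluene at 90 °C to give the bridgehead bromo lactone F1. Radical debromination with Bu3SnH and AIBN in toluene at 80 °C would then give lactone 5, this time isolated and purified. The route is rejoined at 5, which is decarboxylated on its own in buffered toluene to give 6.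

Step 4. The base may abstract the hindered bridgehead hydrogen instead of the one next to CH2 (giving the isomeric enone), or it may trigger loss of the silyloxy group. The fallback sets out from endoperoxide 7, which would be reduced with thiourea in MeOH at 0 °C to the cis-enediol F2. Site-selective oxidation of the less hindered allylic alcohol (the one next to CH2) with MnO2 in CH2Cl2 would then give 8, where the route is rejoined. Here steric discrimination between two alcohols replaces discrimination between two C–H bonds.

Step 5. The enzyme may discriminate poorly between the enantiomers, or turn over too slowly, because the carbinol sits next to a fully substituted carbon. The fallback sets out from 8, which would be esterified with (2S)-2-methoxy-2-phenylacetic acid (DCC, DMAP, CH2Cl2) to give the (4S,5S) ester F3 and the (4R,5R) ester F4. The two diastereomers would be separated by chromatography, and mild methanolysis of F3 (K2CO3, MeOH, 0 °C) would return 9, where the route is rejoined.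

Further compounds
F1 | step 3 | 4-bromo-8-[(8Z)-heptadec-8-en-1-yl]-8-[(triethylsilyl)oxy]-2-oxabicyclo[2.2.2]oct-5-en-3-one, racemic mixture of isomers | CCCCCCCC/C=C\CCCCCCCC1(O[Si](CC)(CC)CC)CC2OC(=O)C1(Br)C=C2
F2 | step 4 | rac-5-[(8Z)-heptadec-8-en-1-yl]-5-[(triethylsilyl)oxy]cyclohex-2-ene-1,4-diol, hydroxyls cis to each other and trans to the silyloxy group | CCCCCCCC/C=C\CCCCCCC[C@]1(O[Si](CC)(CC)CC)C[C@H](O)C=C[C@@H]1O
F3 | step 5 | (2S)-2-methoxy-2-phenylacetate ester (at the C4 oxygen) of 9 | CCCCCCCC/C=C\CCCCCCC[C@]1(O[Si](CC)(CC)CC)CC(=O)C=C[C@@H]1OC(=O)[C@@H](OC)c1ccccc1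
F4 | step 5 | (2S)-2-methoxy-2-phenylacetate ester (at the C4 oxygen) of the enantiomer of 9 | CCCCCCCC/C=C\CCCCCCC[C@@]1(O[Si](CC)(CC)CC)CC(=O)C=C[C@H]1OC(=O)[C@@H](OC)c1ccccc1
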